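The route cuts the phloroglucinol A ring at C8–C8a and C4a–C5, so the C ring with both stereocentres is made first and the arene last. Two features are exploited: the six A-ring substituents alternate (O at C5, C7, C8a; C at C4a, C6, C8) as in a 1,3,5-tricarbonyl chain, and the C4a–C8a bond is shared with ring C, where it can be installed beforehand as the C=C of a vinylogous thioester. In one operation a diprenylated acetoacetate dianion replaces methanethiolate at C8a and the chain closes onto its own ester through C4a. The precursor is an enantiopure 3-silyloxy-2-aryl-6-methylthio-2,3-dihydropyran-4-one.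

Key step: step 8

Remarks on the chemistry:
- Flavanone numbering (O1, C2, C3, C4, C4a, C5–C8, C8a) is used for the atoms of the key step, also in its precursors.
- 1-(tert-Butyldimethylsilyloxy)propan-2-one (3) is assumed to be a catalogue compound; otherwise it is one silylation away from hydroxyacetone.
- The 4′-oxygen is carried as a TIPS ether and the 3-oxygen as a TBS ether. An aryl TBS ether would be at risk from the thiolate and methoxide set free in the key step, and a free 4′-phenoxide would open a path to C2 epimerisation.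
- In the key step the keto ester dianion is used in excess with LDA as the limiting reagent, so that no free amide base meets the pyranone.

Step 1
Reactants: 1 4-hydroxybenzaldehyde
Product: 2 4-(triisopropylsilyloxy)benzaldehyde
Conditions: TIPSCl (1.1 equiv), imidazole (2 equiv), DMF, rt
Reagents that add atoms: chlorotriisopropylsilane, CC(C)[Si](Cl)(C(C)C)C(C)C
Why: Imidazole-promoted O-silylation of a phenol is routine, and the bulky TIPS ether is chosen because it withstands the amide bases, thiolate and methoxide met in steps 4 and 8.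

Step 2
Reactants: 2 4-(triisopropylsilyloxy)benzaldehyde; 3 1-(tert-butyldimethylsilyloxy)propan-2-one
Product: 4 (3R,4R)-3-(tert-butyldimethylsilyloxy)-4-hydroxy-4-[4-(triisopropylsilyloxy)phenyl]butan-2-one
Conditions: D-proline (30 mol%), 3 (5 equiv), DMSO, 4 °C → rt
Reagents that add atoms: none
Why: Proline-type enamine aldol of an α-oxygenated ketone: the (E)-enamine formed on the oxygen-bearing carbon of 3 adds to the carboxylic-acid-activated aldehyde through a chair-like hydrogen-bonded transition state, so the enamine geometry sets the anti relationship and the D-catalyst the (3R,4R) sense (mirror image of the 3S,4S anti diols that L-proline gives with hydroxyacetone), the minor syn isomer being removed by chromatography.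

Step 3
Reactants: 4 (3R,4R)-3-(tert-butyldimethylsilyloxy)-4-hydroxy-4-[4-(triisopropylsilyloxy)phenyl]butan-2-one
Product: 5 (3R,4R)-3-(tert-butyldimethylsilyloxy)-4-(triethylsilyloxy)-4-[4-(triisopropylsilyloxy)phenyl]butan-2-one
Conditions: TESCl (1.3 equiv), imidazole (2.5 equiv), CH2Cl2, 0 °C → rt
Reagents that add atoms: chlorotriethylsilane, CC[Si](Cl)(CC)CC
Why: Silylation of the secondary benzylic alcohol as an acid-labile TES ether masks the only free OH (no xanthate formation or retro-aldol in step 4) without touching either stereocentre.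

Step 4
Reactants: 5 (3R,4R)-3-(tert-butyldimethylsilyloxy)-4-(triethylsilyloxy)-4-[4-(triisopropylsilyloxy)phenyl]butan-2-one
Product: 7 (4R,5R)-4-(tert-butyldimethylsilyloxy)-1,1-bis(methylthio)-5-(triethylsilyloxy)-5-[4-(triisopropylsilyloxy)phenyl]pent-1-en-3-one, via dilithium ene-1,1-dithiolate 6 (not isolated)
Conditions: LiHMDS (2.2 equiv), THF, –78 °C; CS2 (1.2 equiv), –78 → 0 °C; MeI (2.5 equiv), 0 °C → rt
Reagents that add atoms: carbon disulfide, S=C=S; iodomethane, CI
Why: Standard α-oxoketene dithioacetal synthesis: kinetic deprotonation at the unhindered methyl group, C-addition of the enolate to CS2, a second deprotonation to the ene-dithiolate and double S-methylation, the hindered C–H next to the silyloxy group staying untouched at low temperature.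

Step 5
Reactants: 7 (4R,5R)-4-(tert-butyldimethylsilyloxy)-1,1-bis(methylthio)-5-(triethylsilyloxy)-5-[4-(triisopropylsilyloxy)phenyl]pent-1-en-3-one
Product: 9 (2R,3R)-3-(tert-butyldimethylsilyloxy)-6-(methylthio)-2-[4-(triisopropylsilyloxy)phenyl]-2,3-dihydro-4H-pyran-4-one, via hydroxy ketene dithioacetal 8 (not isolated)
Conditions: TFA (5 equiv), H2O (2 equiv), CH2Cl2, 0 °C → rt
Reagents that add atoms: none
Why: Acid cleaves the TES ether and the freed hydroxyl adds to the protonated ketene dithioacetal carbon with loss of methanethiol (6-endo-trig oxa-Michael addition–elimination, the established closure of 5-hydroxy-1,1-bis(methylthio)pent-1-en-3-ones to 6-methylthio-2,3-dihydropyran-4-ones); O3 stays silylated so the furanone mode is blocked, and no bond to C2 or C3 is broken, so the anti aldol becomes the trans (2R,3R) ring.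

Step 6
Reactants: 10 methyl acetoacetate; 11 prenyl bromide (1-bromo-3-methylbut-2-ene)
Product: 13 methyl 7-methyl-3-oxooct-6-enoate, via acetoacetate dianion 12 (not isolated)
Conditions: NaH (1.1 equiv), THF, 0 °C; n-BuLi (1.05 equiv), 0 °C; 11 (1.0 equiv), 0 °C → rt; 1 M HCl quench
Reagents that add atoms: none
Why: γ-Alkylation of the acetoacetate dianion: the terminal carbanion is the most basic and nucleophilic site and reacts by SN2 at the primary carbon of the allylic bromide.

Step 7
Reactants: 13 methyl 7-methyl-3-oxooct-6-enoate; 11 prenyl bromide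
Product: 14 methyl 7-methyl-2-(3-methylbut-2-en-1-yl)-3-oxooct-6-enoate (racemic)
Conditions: K2CO3 (1.5 equiv), 11 (1.0 equiv), acetone, 50 °C
Reagents that add atoms: none
Why: Classical acetoacetic ester C-alkylation at the doubly activated C2 with an allylic bromide under mild carbonate conditions, one equivalent of bromide limiting dialkylation; the new centre is racemic and is destroyed in step 8.

Step 8
Reactants: 9 (2R,3R)-3-(tert-butyldimethylsilyloxy)-6-(methylthio)-2-[4-(triisopropylsilyloxy)phenyl]-2,3-dihydro-4H-pyran-4-one; 14 methyl 7-methyl-2-(3-methylbut-2-en-1-yl)-3-oxooct-6-enoate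
Product: 17 (2R,3R)-3-(tert-butyldimethylsilyloxy)-5,7-dihydroxy-6,8-bis(3-methylbut-2-en-1-yl)-2-[4-(triisopropylsilyloxy)phenyl]chroman-4-one, via dilithium dienediolate 15 (not isolated), via substitution product 16 (not isolated)
Conditions: 14 (2.5 equiv), LDA (4.9 equiv), THF, –78 → 0 °C; 9 (1 equiv), –78 °C → rt; AcOH, then aq NaH2PO4
Reagents that add atoms: none
Why: Proposed new method: the γ-carbon of dianion 15, its most basic and softest terminus, adds to C8a of the vinylogous thioester 9 and methanethiolate is expelled (addition–elimination), any 1,2-addition at the hindered, ester-like C4 carbonyl being reversible whereas thiolate loss is not; the surplus dianion then removes the doubly activated C8–H of 16, the resulting extended enolate attacks the ester carbon through C4a, methoxide leaves and two enolisations give the phloroglucinol. The closest known reaction types are the aromatic annulations of β-(methylthio)enones and α-oxoketene dithioacetals with β-keto ester dianions and the base-induced Claisen cyclisation of 3,5,7-triketo esters to acylphloroglucinols. The ring closes in a 6-exo-trig Claisen (Dieckmann-type) mode that is enolexo with respect to the C4 enolate (C8=C8a of the dienolate lies inside the new ring), and the alternative aldol closure of C6 onto C4 is impossible because it would place the C4a=C8a bond at a bridgehead. No stereocentre is created; C2 and C3 should survive because the chain protons at C6 and C8 are far more acidic than C3–H, no free amide base is present and the sequence ends in phenoxides that no longer activate C3–H or the C2–O1 bond. The required site selectivity (γ-carbon and not C2 or oxygen of the keto ester; substitution and not enolisation of 9) is secured by the higher charge density and lower hindrance of the terminal carbanion of 15, by the soft thiolate-bearing acceptor carbon and by running the addition at –78 °C.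

Step 9
Reactants: 17 (2R,3R)-3-(tert-butyldimethylsilyloxy)-5,7-dihydroxy-6,8-bis(3-methylbut-2-en-1-yl)-2-[4-(triisopropylsilyloxy)phenyl]chroman-4-one
Product: 18 6,8-diprenylaromadendrin, (2R,3R)-3,5,7-trihydroxy-2-(4-hydroxyphenyl)-6,8-bis(3-methylbut-2-en-1-yl)chroman-4-one
Conditions: TBAF (5 equiv), AcOH (5 equiv), THF, 0 °C → rt, argon
Reagents that add atoms: none
Why: Fluoride cleaves both silyl ethers through pentacoordinate silicon, and the acetic acid buffer keeps the medium neither basic (no C2/C3 epimerisation, ring opening or aerial oxidation of the 3-hydroxyflavanone) nor strongly acidic (no cyclisation of the o-prenylphenols to chromans).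

Compound list
1 | 4-hydroxybenzaldehyde | O=Cc1ccc(O)cc1 | starting material
2 | 4-(triisopropylsilyloxy)benzaldehyde | O=Cc1ccc(O[Si](C(C)C)(C(C)C)C(C)C)cc1 | intermediate
3 | 1-(tert-butyldimethylsilyloxy)propan-2-one | CC(=O)CO[Si](C)(C)C(C)(C)C | starting material
4 | (3R,4R)-3-(tert-butyldimethylsilyloxy)-4-hydroxy-4-[4-(triisopropylsilyloxy)phenyl]butan-2-one | CC(=O)[C@H](O[Si](C)(C)C(C)(C)C)[C@H](O)c1ccc(O[Si](C(C)C)(C(C)C)C(C)C)cc1 | intermediate
5 | (3R,4R)-3-(tert-butyldimethylsilyloxy)-4-(triethylsilyloxy)-4-[4-(triisopropylsilyloxy)phenyl]butan-2-one | CC(=O)[C@H](O[Si](C)(C)C(C)(C)C)[C@H](O[Si](CC)(CC)CC)c1ccc(O[Si](C(C)C)(C(C)C)C(C)C)cc1 | intermediate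
6 | dilithium (4R,5R)-4-(tert-butyldimethylsilyloxy)-3-oxo-5-(triethylsilyloxy)-5-[4-(triisopropylsilyloxy)phenyl]pent-1-ene-1,1-bis(thiolate) (not isolated) | [Li+].[Li+].[S-]C([S-])=CC(=O)[C@H](O[Si](C)(C)C(C)(C)C)[C@H](O[Si](CC)(CC)CC)c1ccc(O[Si](C(C)C)(C(C)C)C(C)C)cc1 | intermediate
7 | (4R,5R)-4-(tert-butyldimethylsilyloxy)-1,1-bis(methylthio)-5-(triethylsilyloxy)-5-[4-(triisopropylsilyloxy)phenyl]pent-1-en-3-one | CSC(SC)=CC(=O)[C@H](O[Si](C)(C)C(C)(C)C)[C@H](O[Si](CC)(CC)CC)c1ccc(O[Si](C(C)C)(C(C)C)C(C)C)cc1 | intermediate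
8 | (4R,5R)-4-(tert-butyldimethylsilyloxy)-5-hydroxy-1,1-bis(methylthio)-5-[4-(triisopropylsilyloxy)phenyl]pent-1-en-3-one (not isolated) | CSC(SC)=CC(=O)[C@H](O[Si](C)(C)C(C)(C)C)[C@H](O)c1ccc(O[Si](C(C)C)(C(C)C)C(C)C)cc1 | intermediate
9 | (2R,3R)-3-(tert-butyldimethylsilyloxy)-6-(methylthio)-2-[4-(triisopropylsilyloxy)phenyl]-2,3-dihydro-4H-pyran-4-one | CSC1=CC(=O)[C@H](O[Si](C)(C)C(C)(C)C)[C@@H](c2ccc(O[Si](C(C)C)(C(C)C)C(C)C)cc2)O1 | intermediate
10 | methyl acetoacetate | COC(=O)CC(C)=O | starting material
11 | prenyl bromide (1-bromo-3-methylbut-2-ene) | CC(C)=CCBr | starting material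
12 | lithium sodium dianion of methyl acetoacetate (not isolated) | [Na+].[Li+].COC([O-])=CC([O-])=C | intermediate
13 | methyl 7-methyl-3-oxooct-6-enoate | COC(=O)CC(=O)CCC=C(C)C | intermediate
14 | methyl 7-methyl-2-(3-methylbut-2-en-1-yl)-3-oxooct-6-enoate (racemic) | COC(=O)C(CC=C(C)C)C(=O)CCC=C(C)C | intermediate
15 | dilithium dienediolate (dianion) of 14 (not isolated) | [Li+].[Li+].COC([O-])=C(CC=C(C)C)C([O-])=CCC=C(C)C | intermediate
16 | methyl 4-[(2R,3R)-3-(tert-butyldimethylsilyloxy)-4-oxo-2-[4-(triisopropylsilyloxy)phenyl]-3,4-dihydro-2H-pyran-6-yl]-7-methyl-2-(3-methylbut-2-en-1-yl)-3-oxooct-6-enoate (epimer mixture in the chain, present as enolate, not isolated) | COC(=O)C(CC=C(C)C)C(=O)C(CC=C(C)C)C1=CC(=O)[C@H](O[Si](C)(C)C(C)(C)C)[C@@H](c2ccc(O[Si](C(C)C)(C(C)C)C(C)C)cc2)O1 | intermediate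
17 | (2R,3R)-3-(tert-butyldimethylsilyloxy)-5,7-dihydroxy-6,8-bis(3-methylbut-2-en-1-yl)-2-[4-(triisopropylsilyloxy)phenyl]chroman-4-one | CC(C)=CCc1c(O)c(CC=C(C)C)c2c(c1O)C(=O)[C@H](O[Si](C)(C)C(C)(C)C)[C@@H](c1ccc(O[Si](C(C)C)(C(C)C)C(C)C)cc1)O2 | intermediate
18 | 6,8-diprenylaromadendrin, (2R,3R)-3,5,7-trihydroxy-2-(4-hydroxyphenyl)-6,8-bis(3-methylbut-2-en-1-yl)chroman-4-one | CC(C)=CCc1c(O)c(CC=C(C)C)c2c(c1O)C(=O)[C@H](O)[C@@H](c1ccc(O)cc1)O2 | target

Total step count: 9
Longest linear sequence: 7 steps (1 → 2 → 4 → 5 → 7 → 9 → 17 → 18; steps 1, 2, 3, 4, 5, 8, 9)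

Steps most likely to fail

1. Step 8 (Proposed new method). What may go wrong:
- proton abstraction at C3 of 9 by the dianion, followed by β-elimination of the ring oxygen (ring opening and loss of both stereocentres);
- the sequence stopping at the open-chain stage, because the ester next to an enolate is attacked too slowly;
- desilylation of the phenol by methoxide or thiolate.

Fallback (known chemistry; sets out from 1, comes back at 18): the classical chalcone-epoxide route to trans-3-hydroxyflavanones. Compound 1 is protected with MOMCl and i-Pr2NEt as 4-(methoxymethoxy)benzaldehyde F1. Commercial 2,4,6-trihydroxyacetophenone is C-prenylated twice with 11 in aqueous KOH to give 1-[2,4,6-trihydroxy-3,5-bis(3-methylbut-2-en-1-yl)phenyl]ethan-1-one F2, which is protected with NaH and MOMCl as 1-[2,4,6-tris(methoxymethoxy)-3,5-bis(3-methylbut-2-en-1-yl)phenyl]ethan-1-one F3. Claisen–Schmidt condensation of F3 with F1 (KOH, EtOH) should give (E)-3-[4-(methoxymethoxy)phenyl]-1-[2,4,6-tris(methoxymethoxy)-3,5-bis(3-methylbut-2-en-1-yl)phenyl]prop-2-en-1-one F4. Juliá–Colonna epoxidation (poly-L-leucine, urea–H2O2, DBU, THF) should give [(2R,3S)-3-[4-(methoxymethoxy)phenyl]oxiran-2-yl][2,4,6-tris(methoxymethoxy)-3,5-bis(3-methylbut-2-en-1-yl)phenyl]methanone F5; the nucleophilic oxidant leaves the prenyl groups alone. Methanolic HCl at 40–45 °C then removes the MOM groups, and the freed ortho phenol opens the epoxide at the benzylic carbon with inversion (6-endo), which should give 18 directly.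

2. Step 2. What may go wrong:
- sluggish addition of the enamine to the electron-rich aldehyde;
- enamine formation on the methyl side of 3, leading to the linear aldol;
- modest anti/syn or facial selectivity.

Fallback (sets out from 2, comes back at 5): a reagent-controlled boron aldol in place of amine catalysis. The E(O)-enol borinate made from S-tert-butyl 2-(tert-butyldimethylsilyloxy)ethanethioate, a menthone-derived bis(menthylmethyl)boron bromide (enantiomer chosen for the 2R,3R series) and Et3N should add to 2 through a closed chair transition state. This should give the anti adduct S-tert-butyl (2R,3R)-2-(tert-butyldimethylsilyloxy)-3-hydroxy-3-[4-(triisopropylsilyloxy)phenyl]propanethioate F6. Silylation (TESCl, imidazole) gives S-tert-butyl (2R,3R)-2-(tert-butyldimethylsilyloxy)-3-(triethylsilyloxy)-3-[4-(triisopropylsilyloxy)phenyl]propanethioate F7. Transamidation (MeNHOMe·HCl, i-PrMgCl) gives the Weinreb amide (2R,3R)-2-(tert-butyldimethylsilyloxy)-N-methoxy-N-methyl-3-(triethylsilyloxy)-3-[4-(triisopropylsilyloxy)phenyl]propanamide F8, and MeMgBr converts F8 into 5.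

3. Step 5. What may go wrong:
- ionisation of the 4-silyloxybenzylic C–O bond under acid, with epimerisation at C2 or elimination;
- premature loss of the TBS ether, which would open the furanone pathway.

Fallback (sets out from 7, comes back at 9): the ring is closed under basic, non-ionising conditions in two separate operations. Buffered HF·pyridine (pyridine, THF, 0 °C) removes only the TES group, and alcohol 8 is isolated. Catalytic DBU in MeCN at rt then closes the ring by alkoxide-type addition–elimination with loss of methanethiol, giving 9.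

Further compounds
F1 | step 8 | 4-(methoxymethoxy)benzaldehyde | COCOc1ccc(C=O)cc1
F2 | step 8 | 1-[2,4,6-trihydroxy-3,5-bis(3-methylbut-2-en-1-yl)phenyl]ethan-1-one | CC(=O)c1c(O)c(CC=C(C)C)c(O)c(CC=C(C)C)c1O
F3 | step 8 | 1-[2,4,6-tris(methoxymethoxy)-3,5-bis(3-methylbut-2-en-1-yl)phenyl]ethan-1-one | CC(=O)c1c(OCOC)c(CC=C(C)C)c(OCOC)c(CC=C(C)C)c1OCOC
F4 | step 8 | (E)-3-[4-(methoxymethoxy)phenyl]-1-[2,4,6-tris(methoxymethoxy)-3,5-bis(3-methylbut-2-en-1-yl)phenyl]prop-2-en-1-one | COCOc1ccc(/C=C/C(=O)c2c(OCOC)c(CC=C(C)C)c(OCOC)c(CC=C(C)C)c2OCOC)cc1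
F5 | step 8 | [(2R,3S)-3-[4-(methoxymethoxy)phenyl]oxiran-2-yl][2,4,6-tris(methoxymethoxy)-3,5-bis(3-methylbut-2-en-1-yl)phenyl]methanone | COCOc1ccc([C@@H]2O[C@H]2C(=O)c3c(OCOC)c(CC=C(C)C)c(OCOC)c(CC=C(C)C)c3OCOC)cc1
F6 | step 2 | S-tert-butyl (2R,3R)-2-(tert-butyldimethylsilyloxy)-3-hydroxy-3-[4-(triisopropylsilyloxy)phenyl]propanethioate | CC(C)(C)SC(=O)[C@H](O[Si](C)(C)C(C)(C)C)[C@H](O)c1ccc(O[Si](C(C)C)(C(C)C)C(C)C)cc1
F7 | step 2 | S-tert-butyl (2R,3R)-2-(tert-butyldimethylsilyloxy)-3-(triethylsilyloxy)-3-[4-(triisopropylsilyloxy)phenyl]propanethioate | CC(C)(C)SC(=O)[C@H](O[Si](C)(C)C(C)(C)C)[C@H](O[Si](CC)(CC)CC)c1ccc(O[Si](C(C)C)(C(C)C)C(C)C)cc1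
F8 | step 2 | (2R,3R)-2-(tert-butyldimethylsilyloxy)-N-methoxy-N-methyl-3-(triethylsilyloxy)-3-[4-(triisopropylsilyloxy)phenyl]propanamide | CON(C)C(=O)[C@H](O[Si](C)(C)C(C)(C)C)[C@H](O[Si](CC)(CC)CC)c1ccc(O[Si](C(C)C)(C(C)C)C(C)C)cc1
F0 | step 5 | none | none
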